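**Retrosynthetic overview**
1. The target is the 2β,3β,11β‑triol of the 19‑carbon gibberellin lactone acid, that is 11β‑hydroxy‑gibberellin A‑thirty‑four. The last disconnection is the C11–O bond, made by a late enzymatic C–H hydroxylation of the 2β,3β‑diol 5 (gibberellin A‑thirty‑four).
2. Diol 5 is disconnected at C2–O (enolate hydroxylation from the open β face) with C3 reset by ketone reduction, leading back to the 3‑ketone 2.
3. Ketone 2 comes from gibberellin A‑four (1) by alcohol oxidation.
4. Ring order: no ring is formed. Rings A, B, C and D and the 19,10‑lactone, with the C4, C5, C6, C8, C9, C10 and C13 stereocentres, are taken intact from 1; the route only adds two oxygens.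

Assumption: gibberellin A‑four, a fermentation product sold in bulk as a plant growth regulator, counts as a cheap commercial starting material; in all names "lactone acid" means the 19‑carbon gibberellin skeleton of gibberellin A‑nine (10‑hydroxy‑20‑norgibberell‑16‑ene‑7,19‑dioic acid 19,10‑lactone: six‑membered ring A, five‑membered ring B, six‑membered ring C, five‑membered ring D, 4β‑methyl, lactone bridge α, 5β‑H, 6β‑CO2H, 9β‑H, C15–C16 bridge β, exocyclic 16(17)‑methylene), with α/β as in the usual gibberellin drawing.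

**Route**

Step 1
Reactants: 1 gibberellin A‑four (3β‑hydroxy lactone acid)
Product: 2 3‑oxo lactone acid (3‑dehydro‑gibberellin A‑four)
Conditions: Dess–Martin periodinane (1.5 equiv), CH2Cl2, 0 °C to rt
Reagents that add atoms: none
Why: Dess–Martin oxidation of the hindered axial 3β‑alcohol proceeds under near‑neutral conditions that leave the free acid, the lactone and the 16‑ene alone; C4 is quaternary, so no stereocentre can epimerise.

Step 2
Reactants: 2 3‑oxo lactone acid
Product: 4 2β‑hydroxy‑3‑oxo lactone acid, via dipotassium enolate carboxylate 3 (not isolated)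
Conditions: KN(SiMe3)2 (2.3 equiv), THF, −78 °C; then 2‑(phenylsulfonyl)‑3‑phenyloxaziridine (1.3 equiv), −78 °C; AcOH quench at −78 °C
Reagents that add atoms: 2‑(phenylsulfonyl)‑3‑phenyloxaziridine (Davis oxaziridine), O=S(=O)(c1ccccc1)N1OC1c1ccccc1
Why: Davis enolate hydroxylation; the ketone can enolise only toward C2, and the oxaziridine attacks the C2=C3 enolate from the β face because the α face is covered by the lactone bridge, giving the equatorial 2β‑OH.

Step 3
Reactants: 4 2β‑hydroxy‑3‑oxo lactone acid
Product: 5 2β,3β‑dihydroxy lactone acid (gibberellin A‑thirty‑four)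
Conditions: LiBH(s‑Bu)3 (3.5 equiv), THF, −78 °C; AcOH quench at −78 °C; NaHCO3 extraction, then acidify to pH 3
Reagents that add atoms: none
Why: Diastereoselective ketone reduction; the bulky trialkylborohydride avoids the axial β trajectory (1β‑H, 5β‑H) and attacks equatorially, giving the axial 3β‑OH cis to 2β‑OH, and the cold acidic quench prevents retro‑aldol epimerisation at C3.

Step 4
Reactants: 5 2β,3β‑dihydroxy lactone acid (gibberellin A‑thirty‑four)
Product: 6 2β,3β,11β‑trihydroxy lactone acid (11β‑hydroxy‑gibberellin A‑thirty‑four; the target)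
Conditions: cytochrome P450 PtmO5 fused to the reductase domain RhFRed, pocket‑engineered variant (E. coli lysate, about 1 mol% haem enzyme), NADP+ (cat.), D‑glucose (3 equiv), glucose dehydrogenase, air, K2HPO4/KH2PO4 buffer pH 8.0, 5% DMSO, 25 °C; extraction at pH 4, reversed‑phase HPLC
Reagents that add atoms: dioxygen, O=O
Why: Proposed new method: PtmO5 hydroxylates the endo C11–H of an ent‑kauranoid, whose bicyclo[3.2.1]octane C/D unit is the same as in gibberellins, but it has not been used on a ring‑B‑contracted 19,10‑lactone gibberellin, so a variant with the ring A/B pocket reshaped by a focused site‑saturation library screened on 5 is proposed; with ring D held over the haem, the ferryl‑oxo (tetravalent iron) porphyrin radical cation abstracts the axial 11β‑H that lies beside the C15–C16 bridge, and hydroxyl rebound on the same face before the ring C radical can invert forms the C11–O bond with retention (11β‑OH), while the bridgehead C13–H and the 16‑ene π bond point away from the oxidant; the closest known reaction type is P450 C11 hydroxylation of ent‑kauranes and P450 hydroxylation of gibberellins at C13.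

**Compound list**
1 | gibberellin A‑four (3β‑hydroxy lactone acid; 19,10‑lactone α, 5β‑H, 6β‑CO2H, 9β‑H, 16(17)‑ene) | C=C1C[C@]23C[C@H]1CC[C@H]2[C@@]12CC[C@H](O)[C@@](C)(C(=O)O1)[C@H]2[C@@H]3C(=O)O | starting material
2 | 3‑oxo lactone acid (3‑dehydro‑gibberellin A‑four) | C=C1C[C@]23C[C@H]1CC[C@H]2[C@@]12CCC(=O)[C@@](C)(C(=O)O1)[C@H]2[C@@H]3C(=O)O | intermediate
3 | dipotassium enolate carboxylate of 2 (C2=C3 enolate, C7 carboxylate) | C=C1C[C@]23C[C@H]1CC[C@H]2[C@@]12CC=C([O-])[C@@](C)(C(=O)O1)[C@H]2[C@@H]3C(=O)[O-].[K+].[K+] | intermediate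
4 | 2β‑hydroxy‑3‑oxo lactone acid | C=C1C[C@]23C[C@H]1CC[C@H]2[C@@]12C[C@H](O)C(=O)[C@@](C)(C(=O)O1)[C@H]2[C@@H]3C(=O)O | intermediate
5 | 2β,3β‑dihydroxy lactone acid (gibberellin A‑thirty‑four) | C=C1C[C@]23C[C@H]1CC[C@H]2[C@@]12C[C@H](O)[C@H](O)[C@@](C)(C(=O)O1)[C@H]2[C@@H]3C(=O)O | intermediate
6 | 2β,3β,11β‑trihydroxy lactone acid (11β‑hydroxy‑gibberellin A‑thirty‑four; CNP0322347.1) | C=C1C[C@]23C[C@H]1C[C@H](O)[C@H]2[C@@]12C[C@H](O)[C@H](O)[C@@](C)(C(=O)O1)[C@H]2[C@@H]3C(=O)O | target

**Step count and risks**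
Total steps: 4. Longest linear sequence: 4.

Steps most likely to fail:

Step 4 (the new enzymatic 11β‑hydroxylation). The variant may not accept the polar diol acid, or may oxidise C12 or the 16‑ene instead. The fallback uses known chemistry, sets out from 5 and comes back at 6. Compound 5 is converted with 2,2‑dimethoxypropane and pyridinium p‑toluenesulfonate into the 2,3‑acetonide of the diol acid F1, and the acid is esterified (2‑(trimethylsilyl)ethanol, EDC, DMAP) to the 2‑(trimethylsilyl)ethyl ester of the acetonide F2. Ozonolysis (O3, CH2Cl2/MeOH, −78 °C; Me2S) gives the 17‑nor‑16‑ketone F3. Me3SiCH2MgCl/CeCl3 adds from the exo face (the C14 side) to give the 16‑endo‑hydroxy‑16‑(trimethylsilylmethyl) compound F4, whose hydroxyl sits next to 11β‑H. A hypoiodite reaction (PhI(OAc)2, I2, hν) generates the alkoxy radical, which abstracts 11β‑H by 1,5‑hydrogen transfer and closes to the 11β,16‑epoxy (tetrahydrofuran) compound F5; the C9–H is the competing site. BF3·OEt2 then opens this β‑silyl ether in a Peterson‑type elimination that regenerates only the exocyclic 16(17)‑ene and frees the 11β‑hydroxyl, giving the protected target F6. Bu4NF removes the silylethyl ester to give the target 2,3‑acetonide F7, and aqueous AcOH removes the acetonide to give 6.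

Step 3 (facial selectivity of the ketone reduction). Hydride may instead enter from the β face and give the 3α‑epimer, and the lithium 3‑alkoxide can epimerise by retro‑aldol cleavage if the mixture warms. The fallback bypasses the ketone altogether: it sets out from 1 and comes back at 5. Recombinant gibberellin 2‑oxidase (a divalent‑iron, 2‑oxoglutarate‑dependent dioxygenase, for example the runner‑bean enzyme expressed in E. coli) with FeSO4, 2‑oxoglutaric acid, ascorbic acid and air at pH 7.5 hydroxylates C2β–H of 1 directly, which is its native reaction, so C3 is never touched. It passes through no new compound (none F0).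

Step 2 (enolate hydroxylation of the keto acid dianion). The dipotassium salt may be poorly soluble at −78 °C, the enolate may add to the sulfonimine by‑product, or the α‑ketol may isomerise. The fallback sets out from 2 and comes back at 4 by a Rubottom oxidation under non‑basic conditions. Me3SiOTf/Et3N converts 2 into the bis(trimethylsilyl) derivative (C2=C3 silyl enol ether and silyl ester) F8. Dimethyldioxirane (1.0 equiv, acetone, −78 to −40 °C) epoxidises the electron‑rich enol ether from the β face in preference to the 16‑ene, and silyl migration gives the 2β‑trimethylsilyloxy‑3‑ketone trimethylsilyl ester F9. Aqueous citric acid in MeOH cleaves both silyl groups to give 4.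

**Further compounds**
F1 | step 4 | 2,3‑acetonide of the diol acid | C=C1C[C@]23C[C@H]1CC[C@H]2[C@@]12C[C@@H]4OC(C)(C)O[C@@H]4[C@@](C)(C(=O)O1)[C@H]2[C@@H]3C(=O)O
F2 | step 4 | 2‑(trimethylsilyl)ethyl ester of the acetonide | C=C1C[C@]23C[C@H]1CC[C@H]2[C@@]12C[C@@H]4OC(C)(C)O[C@@H]4[C@@](C)(C(=O)O1)[C@H]2[C@@H]3C(=O)OCC[Si](C)(C)C
F3 | step 4 | 17‑nor‑16‑ketone | O=C1C[C@]23C[C@H]1CC[C@H]2[C@@]12C[C@@H]4OC(C)(C)O[C@@H]4[C@@](C)(C(=O)O1)[C@H]2[C@@H]3C(=O)OCC[Si](C)(C)C
F4 | step 4 | 16‑endo‑hydroxy‑16‑(trimethylsilylmethyl) compound | C[Si](C)(C)C[C@]1(O)C[C@]23C[C@H]1CC[C@H]2[C@@]12C[C@@H]4OC(C)(C)O[C@@H]4[C@@](C)(C(=O)O1)[C@H]2[C@@H]3C(=O)OCC[Si](C)(C)C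
F5 | step 4 | 11β,16‑epoxy (tetrahydrofuran) compound | C[Si](C)(C)C[C@]1(O5)C[C@]23C[C@H]1C[C@H]5[C@H]2[C@@]12C[C@@H]4OC(C)(C)O[C@@H]4[C@@](C)(C(=O)O1)[C@H]2[C@@H]3C(=O)OCC[Si](C)(C)C
F6 | step 4 | protected target (11β‑hydroxy, 16‑ene, acetonide, silylethyl ester) | C=C1C[C@]23C[C@H]1C[C@H](O)[C@H]2[C@@]12C[C@@H]4OC(C)(C)O[C@@H]4[C@@](C)(C(=O)O1)[C@H]2[C@@H]3C(=O)OCC[Si](C)(C)C
F7 | step 4 | target 2,3‑acetonide | C=C1C[C@]23C[C@H]1C[C@H](O)[C@H]2[C@@]12C[C@@H]4OC(C)(C)O[C@@H]4[C@@](C)(C(=O)O1)[C@H]2[C@@H]3C(=O)O
F0 | step 3 | none | none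
F8 | step 2 | bis(trimethylsilyl) derivative (C2=C3 silyl enol ether and silyl ester) | C=C1C[C@]23C[C@H]1CC[C@H]2[C@@]12CC=C(O[Si](C)(C)C)[C@@](C)(C(=O)O1)[C@H]2[C@@H]3C(=O)O[Si](C)(C)C
F9 | step 2 | 2β‑trimethylsilyloxy‑3‑ketone trimethylsilyl ester | C=C1C[C@]23C[C@H]1CC[C@H]2[C@@]12C[C@H](O[Si](C)(C)C)C(=O)[C@@](C)(C(=O)O1)[C@H]2[C@@H]3C(=O)O[Si](C)(C)C
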